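Remark (assumption): the locants C1–C8a used in the discussion count the naphthalene from the aryl-bearing carbon (C1 aryl, C2 OH, C3 CHO, C4 H, C7 OH, C8 OMe), while the compound list uses systematic names. Rotation about the C1–aryl bond is taken to be fast, so no atropisomers are considered.

## Analysis of the target

Vitrofolal B (21) is a 1-arylnaphthalene. Ring A (C4a, C5–C8, C8a) carries a free hydroxyl at C7 and a methoxy group at C8. Ring B (C1–C4, C4a, C8a) carries the 3,4-dimethoxyphenyl ring C at C1, a hydroxyl at C2, a formyl group at C3 and hydrogen at C4. There is no stereocentre, and the C1–aryl axis has no ortho substituent on ring C, so nothing stereochemical has to be set. The sensitive parts are the ortho-hydroxy aldehyde (Dakin cleavage by peroxide, reduction, condensation), the electron-rich naphthol and catechol-type ring A (oxidation), and the two neighbouring oxygens on C7 and C8, which must end up different. The difficulty is the contiguous, fully substituted C1–C2–C3 edge of ring B: three different substituents in a fixed order, with C1 further crowded by the peri methoxy group, so that late functionalization of a preformed naphthalene would be a regiochemical gamble. The feature the plan rests on is that C2 is the only heteroatom-bearing carbon of ring B and lies between two carbon-substituted ring carbons, C1 and C3, while C4 carries only hydrogen. If C2 is removed and C1 is joined to C3, what remains is the five-membered ring of a 3-aryl-1H-indene with the formyl carbon on its C2 and the future C4 as its CH2. Ring B is therefore an indene ring plus one inserted carbon.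

## Retrosynthetic reasoning

**21 from 20.** Only the O–CH2Ph bond at C7 is cut. A benzyl ether is chosen because it survives strong base, organometallic reagents, zerovalent palladium and a carbene, and it keeps ring A non-phenolic until the end. The forward reaction must remove it without reducing the formyl group.

**20 from 16 (through 17, 18 and 19).** The C2–O bond is traced back to a C2–Br bond and the formyl group to its dimethyl acetal. The bromide is the handle that the ring-forming step leaves at exactly this carbon. The acetal is kept until the oxidant is destroyed, so the ortho-hydroxy aldehyde never meets peroxide.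

**16 from 13 and 14.** C2 is excised: the C1–C2 and C2–C3 bonds are cut and C1 is rejoined to C3 as the double bond of indene 13, with C4 becoming the ring CH2. The cut is made here because C2 is the one ring carbon with a heteroatom and two fully substituted neighbours, and a carbene carbon from bromoform 14 arrives with the halogen already attached. The gain is a ring B whose substitution pattern is fixed by the position of one double bond. The forward reaction must add to a hindered tetrasubstituted alkene and open the cyclopropane 15 to the aromatic ring.

**13 from 12, and 12 from 10 (through 11).** The acetal goes back to enal 12. The indene double bond (C1–C3 in target locants) is then cut by a retro-aldol condensation to keto aldehyde 10. Only the aldehyde can enolize and only the diaryl ketone is within reach as electrophile, so there is nothing regiochemical to control. The bond made here is the one the ring expansion later breaks; its task is to hold C1 and C3 together so that the carbene carbon is delivered between them.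

**10 from 8 and 9.** The aryl–CH2 bond (C4a–C4) is cut. A Heck reaction with prop-2-en-1-ol 9 brings in C4, C3 and the formyl carbon in one step, already at the aldehyde oxidation level.

**8 from 7, and 7 from 4 and 5 (through 6).** The diaryl ketone is cut at the bond between C1 and ring C. The Grignard reagent 6 made from 5 adds to aldehyde 4, and the carbinol 7 is oxidized. The cut is on the ring C side because ring A already carries the aldehyde from the starting material and the ring C nucleophile is simple.

**4 from 3, 3 from 2, 2 from 1.** The ring bromine sits para to the benzyloxy group and is introduced by electrophilic substitution. The two phenols of 1 are told apart through the dianion: O3 is benzylated first, then the chelated O2 is methylated.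

## Alternatives that were turned down

**Alternative 1: Dieckmann closure of ring B at C2–C3.**
- Disconnection and key step: the diester methyl 3-{4-(benzyloxy)-2-[1-(3,4-dimethoxyphenyl)-2-methoxy-2-oxoethyl]-3-methoxyphenyl}propanoate A1 would be treated with NaOMe. The propanoate α-carbon (C3) would attack the diarylacetate ester carbon (C2) to give the enolized keto ester methyl 6-(benzyloxy)-4-(3,4-dimethoxyphenyl)-3-hydroxy-5-methoxy-1,4-dihydronaphthalene-2-carboxylate A2. Dehydrogenation and conversion of the ester into the aldehyde would follow.
- For it: a classical, unstrained six-membered closure, and the C2 oxygen arrives with the ring, so no halogen-to-oxygen exchange is needed. On that point it is stronger than the chosen route.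
- Against it: in A1 the diarylacetate C1–H is far more acidic than the propanoate CH2. Base therefore mainly forms the C1 enolate, which deactivates the very carbonyl (C2) that must be attacked and can close the other way onto the propanoate carbonyl to a non-enolizable quaternary keto ester. A2 can then arise only by equilibration through retro-Claisen cleavage.
- Comparison: A1 needs a crowded diarylacetate (a one-carbon homologation of the diaryl ketone) in addition to the side chain, and A2 still needs aromatization plus a reduction and an oxidation. The sequence is longer. The chosen route offers the aldehyde oxidation level from the Heck step onwards and a ring formation whose outcome does not depend on an equilibrium.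

**Alternative 2: carbene-catalysed crossed benzoin closure at C1–C2.**
- Disconnection and key step: the same keto aldehyde 10 would be treated with a triazolium-derived N-heterocyclic carbene and DBU. The aldehyde carbon, as an acyl-anion equivalent, would add to the diaryl ketone carbon and give the tertiary α-ketol 7-(benzyloxy)-1-(3,4-dimethoxyphenyl)-1-hydroxy-8-methoxy-3,4-dihydronaphthalen-2(1H)-one A3. Formylation at C3 and loss of water would then aromatize ring B.
- For it: catalytic and atom-economical, with the C2 oxygen in place directly. On paper it is one step shorter from 10 (three operations against four), so on step count it is stronger.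
- Against it: the acyl-anion equivalent is bulky and must attack a ketone that has two ortho substituents on ring A and is deactivated by the para-methoxy of ring C. The addition is reversible. Under the amine base the same substrate has an easier path, the five-membered aldol condensation to 12, which is precisely what the chosen route uses on purpose.
- Comparison: the chosen route works with the intrinsic reactivity of 10 instead of against it, carries the formyl carbon from the start, and fixes the order aryl–oxygen–formyl by an irreversible ring expansion.

**Alternative 3: ring-closing metathesis at C3=C4.**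
- Disconnection and key step: the diene 1-[3-(benzyloxy)-6-ethenyl-2-methoxyphenyl]-3-{[(tert-butyldimethylsilyl)oxy]methyl}-1-(3,4-dimethoxyphenyl)but-3-en-2-one A4 would be treated with the second-generation Grubbs catalyst RuCl2(=CHPh)(PCy3)(H2IMes). Loss of ethylene would give a naphthalen-2(1H)-one that tautomerizes to 7-(benzyloxy)-3-[(tert-butyldimethylsilyloxy)methyl]-1-(3,4-dimethoxyphenyl)-8-methoxynaphthalen-2-ol A5. Desilylation, oxidation of the benzylic alcohol and debenzylation would follow.
- For it: neutral conditions, a closure driven by aromatization, no regiochemical ambiguity, and the C2 oxygen present without a halogen exchange. On mildness of the ring-forming step it is stronger.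
- Against it: A4 has a dibenzylic methine next to a ketone (easily enolized and oxidized) and a 1,1-disubstituted, electron-poor α-methylene ketone that is a reluctant metathesis partner and a Michael acceptor prone to polymerize. Building A4 takes more C–C bond-forming steps (vinylation of ring A, homologation of the diaryl ketone, addition of a metalated allyl ether, oxidation).
- Comparison: the sequence before and after the closure is clearly longer. The chosen route reaches its precursor through robust steps and concentrates the uncertainty in one step.

Key step: step 9

## Route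

Step 1
Reactants: 1 2,3-dihydroxybenzaldehyde
Product: 2 3-(benzyloxy)-2-hydroxybenzaldehyde
Conditions: NaH (2.2 equiv), DMSO, rt; BnBr (1.0 equiv), rt; aq HCl work-up
Reagents that add atoms: benzyl bromide, BrCc1ccccc1
Why: Williamson etherification of the dianion; the 2-phenoxide is conjugated to and chelated by the formyl group, so the 3-phenoxide is the more nucleophilic oxygen and should take the single equivalent of benzyl bromide.

Step 2
Reactants: 2 3-(benzyloxy)-2-hydroxybenzaldehyde
Product: 3 3-(benzyloxy)-2-methoxybenzaldehyde
Conditions: MeI, K2CO3, DMF, rt
Reagents that add atoms: iodomethane, CI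
Why: Williamson O-methylation of the remaining acidic ortho-formyl phenol; the benzyl ether and the aldehyde are inert to carbonate.

Step 3
Reactants: 3 3-(benzyloxy)-2-methoxybenzaldehyde
Product: 4 3-(benzyloxy)-6-bromo-2-methoxybenzaldehyde
Conditions: NBS, DMF, rt
Reagents that add atoms: N-bromosuccinimide, O=C1CCC(=O)N1Br
Why: Electrophilic aromatic bromination; the benzyloxy group directs para to C6, whereas the 2-methoxy group is wedged between two substituents, twisted out of conjugation and a weak director. 2,3-Dialkoxybenzaldehydes are known to brominate at this position under these conditions.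

Step 4
Reactants: 5 4-bromo-1,2-dimethoxybenzene; 4 3-(benzyloxy)-6-bromo-2-methoxybenzaldehyde
Product: 7 [3-(benzyloxy)-6-bromo-2-methoxyphenyl](3,4-dimethoxyphenyl)methanol (racemic), via aryl Grignard reagent 6 (not isolated)
Conditions: Mg, I2 (cat.), THF, reflux; then 4, THF, −20 to 0 °C; aq NH4Cl
Reagents that add atoms: magnesium, [Mg] (held only in intermediate 6)
Why: Grignard formation and 1,2-addition to the aldehyde; at low temperature the aryl bromide of 4 should not exchange with an arylmagnesium bromide. The carbinol stereocentre forms racemic and is removed in step 5.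

Step 5
Reactants: 7 [3-(benzyloxy)-6-bromo-2-methoxyphenyl](3,4-dimethoxyphenyl)methanol
Product: 8 [3-(benzyloxy)-6-bromo-2-methoxyphenyl](3,4-dimethoxyphenyl)methanone
Conditions: Dess–Martin periodinane, CH2Cl2, rt
Reagents that add atoms: none
Why: Dess–Martin oxidation of a secondary dibenzylic alcohol to the diaryl ketone under neutral conditions that leave the aryl bromide and the ethers untouched.

Step 6
Reactants: 8 [3-(benzyloxy)-6-bromo-2-methoxyphenyl](3,4-dimethoxyphenyl)methanone; 9 prop-2-en-1-ol (allyl alcohol)
Product: 10 3-[4-(benzyloxy)-2-(3,4-dimethoxybenzoyl)-3-methoxyphenyl]propanal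
Conditions: Pd(OAc)2 (5 mol %), n-Bu4NCl, NaHCO3, DMF, 80 °C
Reagents that add atoms: none
Why: Heck reaction with an allylic alcohol under phosphine-free conditions. Zerovalent palladium inserts into the C–Br bond (activated by the ortho aroyl group), the aryl group adds to the terminal alkene carbon, and β-hydride elimination towards the carbinol carbon gives an enol that tautomerizes to the saturated aldehyde.

Step 7
Reactants: 10 3-[4-(benzyloxy)-2-(3,4-dimethoxybenzoyl)-3-methoxyphenyl]propanal
Product: 12 5-(benzyloxy)-3-(3,4-dimethoxyphenyl)-4-methoxy-1H-indene-2-carbaldehyde, via aldol adduct 11 (not isolated)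
Conditions: piperidine (cat.), AcOH (cat.), toluene, 60 °C
Reagents that add atoms: none
Why: Intramolecular aldol condensation through the enamine of the aldehyde, closing the five-membered ring onto the ketone carbonyl; the aldehyde is the only enolizable carbonyl and the diaryl ketone the only electrophile within reach. Loss of water from the tertiary dibenzylic aldol 11 is driven by conjugation and removes its stereocentres.

Step 8
Reactants: 12 5-(benzyloxy)-3-(3,4-dimethoxyphenyl)-4-methoxy-1H-indene-2-carbaldehyde
Product: 13 5-(benzyloxy)-2-(dimethoxymethyl)-3-(3,4-dimethoxyphenyl)-4-methoxy-1H-indene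
Conditions: HC(OMe)3, MeOH, TsOH·H2O (cat.), rt; Et3N quench
Reagents that add atoms: trimethyl orthoformate, COC(OC)OC; methanol, CO
Why: Acid-catalysed acetalization with the orthoformate as water scavenger; the β-carbon of the enal is fully substituted, so conjugate addition of methanol should not compete. The acetal turns the electron-poor enal into an electron-rich alkene and hides the carbonyl from alkoxide and tribromomethanide in step 9.

Step 9
Reactants: 13 5-(benzyloxy)-2-(dimethoxymethyl)-3-(3,4-dimethoxyphenyl)-4-methoxy-1H-indene; 14 bromoform
Product: 16 7-(benzyloxy)-2-bromo-1-(3,4-dimethoxyphenyl)-3-(dimethoxymethyl)-8-methoxynaphthalene, via dibromocyclopropane 15 (not isolated)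
Conditions: CHBr3 (3 equiv), KOt-Bu (4 equiv, added in portions), hexane/toluene, −20 °C to rt
Reagents that add atoms: none
Why: KOt-Bu deprotonates bromoform and α-elimination of bromide gives singlet dibromocarbene, which adds in a concerted [2+1] cycloaddition to the C2=C3 double bond of the indene to give the cis-fused dibromocyclopropane 15. The bromide lying over the five-membered ring then ionizes while the shared cyclopropane bond opens in the symmetry-allowed disrotatory two-electron electrocyclic sense, giving a 2-bromoallyl cation inside a six-membered ring that is stabilized at one end by the dimethoxyphenyl group. Loss of a proton from the adjacent CH2, directly or after collapse to an allylic bromide and elimination by the excess base, aromatizes ring B. The closest known reaction type is the ring enlargement of indenes to 2-halonaphthalenes with dihalocarbenes. Ring B is thus not closed by a cyclization: the three-membered ring closes by cheletropic addition, and the six-membered ring arises when the bond common to the three- and five-membered rings breaks, the carbene carbon becoming C2 between C1 and C3. The two stereocentres of 15 form racemic and vanish on aromatization, so nothing has to be controlled there. The step needs chemoselectivity for the alkene over the three electron-rich arenes, the acetal C–H and the benzylic OCH2 group, which the electrophilic carbene and the strained, styrene-type tetrasubstituted alkene should provide, and it needs the double bond to stay at C2=C3, because the 1-aryl isomer would place the bromine next to C4. This is secured by adding the base in portions to an excess of the far more acidic bromoform, so that little free alkoxide can deprotonate the indene CH2, and by the 3-aryl isomer being the conjugated, more substituted and therefore favoured one.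

Step 10
Reactants: 16 7-(benzyloxy)-2-bromo-1-(3,4-dimethoxyphenyl)-3-(dimethoxymethyl)-8-methoxynaphthalene
Product: 20 6-(benzyloxy)-4-(3,4-dimethoxyphenyl)-3-hydroxy-5-methoxynaphthalene-2-carbaldehyde, via aryllithium 17 (not isolated), via dimethyl arylboronate 18 (not isolated), via naphthol acetal 19 (not isolated)
Conditions: n-BuLi (1.1 equiv), THF, −78 °C; B(OMe)3, −78 °C to rt; 30% H2O2, aq NaOH, 0 °C; aq Na2SO3; 2 M HCl, THF, rt
Reagents that add atoms: n-butyllithium, [Li]CCCC (lithium held only in intermediate 17); trimethyl borate, COB(OC)OC (boron held only in intermediate 18); hydrogen peroxide, OO; water, O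
Why: Bromine–lithium exchange at −78 °C is faster than any deprotonation and the neighbouring acetal oxygen coordinates lithium; trimethyl borate traps the aryllithium, and alkaline hydrogen peroxide oxidizes the C–B bond with 1,2-migration of the aryl group from boron to oxygen, giving the naphthol at the same carbon. The aldehyde is still an acetal during the oxidation, so Dakin cleavage cannot occur. Once sulfite has destroyed the peroxide, dilute acid hydrolyses the dimethyl acetal.

Step 11
Reactants: 20 6-(benzyloxy)-4-(3,4-dimethoxyphenyl)-3-hydroxy-5-methoxynaphthalene-2-carbaldehyde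
Product: 21 4-(3,4-dimethoxyphenyl)-3,6-dihydroxy-5-methoxynaphthalene-2-carbaldehyde (vitrofolal B)
Conditions: H2 (1 atm), 10% Pd/C, EtOAc, rt
Reagents that add atoms: none
Why: Hydrogenolysis of the aryl benzyl ether over palladium on carbon at atmospheric pressure; the aldehyde is conjugated and hydrogen-bonded to the C2 hydroxyl, which should slow its reduction, and the reaction is stopped as soon as 20 is consumed.

## Compound list

1 | 2,3-dihydroxybenzaldehyde | O=Cc1cccc(O)c1O | starting material
2 | 3-(benzyloxy)-2-hydroxybenzaldehyde | O=Cc1cccc(OCc2ccccc2)c1O | intermediate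
3 | 3-(benzyloxy)-2-methoxybenzaldehyde | COc1c(OCc2ccccc2)cccc1C=O | intermediate
4 | 3-(benzyloxy)-6-bromo-2-methoxybenzaldehyde | COc1c(OCc2ccccc2)ccc(Br)c1C=O | intermediate
5 | 4-bromo-1,2-dimethoxybenzene | COc1ccc(Br)cc1OC | starting material
6 | (3,4-dimethoxyphenyl)magnesium bromide | COc1ccc([Mg]Br)cc1OC | intermediate (not isolated)
7 | [3-(benzyloxy)-6-bromo-2-methoxyphenyl](3,4-dimethoxyphenyl)methanol (racemic) | COc1ccc(C(O)c2c(Br)ccc(OCc3ccccc3)c2OC)cc1OC | intermediate
8 | [3-(benzyloxy)-6-bromo-2-methoxyphenyl](3,4-dimethoxyphenyl)methanone | COc1ccc(C(=O)c2c(Br)ccc(OCc3ccccc3)c2OC)cc1OC | intermediate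
9 | prop-2-en-1-ol (allyl alcohol) | C=CCO | starting material
10 | 3-[4-(benzyloxy)-2-(3,4-dimethoxybenzoyl)-3-methoxyphenyl]propanal | COc1ccc(C(=O)c2c(CCC=O)ccc(OCc3ccccc3)c2OC)cc1OC | intermediate
11 | 5-(benzyloxy)-3-(3,4-dimethoxyphenyl)-3-hydroxy-4-methoxy-2,3-dihydro-1H-indene-2-carbaldehyde (racemic, mixture of diastereomers) | COc1ccc(C2(O)C(C=O)Cc3ccc(OCc4ccccc4)c(OC)c32)cc1OC | intermediate (not isolated)
12 | 5-(benzyloxy)-3-(3,4-dimethoxyphenyl)-4-methoxy-1H-indene-2-carbaldehyde | COc1ccc(C2=C(C=O)Cc3ccc(OCc4ccccc4)c(OC)c32)cc1OC | intermediate
13 | 5-(benzyloxy)-2-(dimethoxymethyl)-3-(3,4-dimethoxyphenyl)-4-methoxy-1H-indene | COC(OC)C1=C(c2ccc(OC)c(OC)c2)c2c(OC)c(OCc3ccccc3)ccc2C1 | intermediate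
14 | bromoform | BrC(Br)Br | starting material
15 | 3-(benzyloxy)-1,1-dibromo-6a-(dimethoxymethyl)-1a-(3,4-dimethoxyphenyl)-2-methoxy-1,1a,6,6a-tetrahydrocyclopropa[a]indene (racemic, ring fusion necessarily cis) | COC(OC)C12Cc3ccc(OCc4ccccc4)c(OC)c3C1(c1ccc(OC)c(OC)c1)C2(Br)Br | intermediate (not isolated)
16 | 7-(benzyloxy)-2-bromo-1-(3,4-dimethoxyphenyl)-3-(dimethoxymethyl)-8-methoxynaphthalene | COC(OC)c1cc2ccc(OCc3ccccc3)c(OC)c2c(-c2ccc(OC)c(OC)c2)c1Br | intermediate
17 | [7-(benzyloxy)-1-(3,4-dimethoxyphenyl)-3-(dimethoxymethyl)-8-methoxynaphthalen-2-yl]lithium | COC(OC)c1cc2ccc(OCc3ccccc3)c(OC)c2c(-c2ccc(OC)c(OC)c2)c1[Li] | intermediate (not isolated)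
18 | dimethyl [7-(benzyloxy)-1-(3,4-dimethoxyphenyl)-3-(dimethoxymethyl)-8-methoxynaphthalen-2-yl]boronate | COC(OC)c1cc2ccc(OCc3ccccc3)c(OC)c2c(-c2ccc(OC)c(OC)c2)c1B(OC)OC | intermediate (not isolated)
19 | 7-(benzyloxy)-1-(3,4-dimethoxyphenyl)-3-(dimethoxymethyl)-8-methoxynaphthalen-2-ol | COC(OC)c1cc2ccc(OCc3ccccc3)c(OC)c2c(-c2ccc(OC)c(OC)c2)c1O | intermediate (not isolated)
20 | 6-(benzyloxy)-4-(3,4-dimethoxyphenyl)-3-hydroxy-5-methoxynaphthalene-2-carbaldehyde | O=Cc1cc2ccc(OCc3ccccc3)c(OC)c2c(-c2ccc(OC)c(OC)c2)c1O | intermediate
21 | 4-(3,4-dimethoxyphenyl)-3,6-dihydroxy-5-methoxynaphthalene-2-carbaldehyde (vitrofolal B) | COc1ccc(-c2c(O)c(C=O)cc3ccc(O)c(OC)c23)cc1OC | target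

## Step count and risk

Total step count: 11. Longest linear sequence: 11 steps, from 1 to 21; compounds 5, 9 and 14 enter in steps 4, 6 and 9, and the Grignard reagent 6 is made and used within step 4.

**Step 9 (key step).**
- What may go wrong: slow addition of the carbene to the crowded tetrasubstituted alkene, so that the carbene is consumed by alkoxide and 13 is recovered. Base-promoted migration of the double bond through the indenyl anion before cyclopropanation would lead to insertion on the wrong side and a bromine next to C4. Insertion of the carbene into the acetal or benzylic C–H bonds is a further possibility.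
- Fallback (sets out from 10, returns at 20): ring B would be built without a carbene.
  - SmI2 (THF, t-BuOH, −78 °C to rt) would couple the ketone carbon with the aldehyde carbon in an intramolecular pinacol reaction to give the cis-diol 7-(benzyloxy)-1-(3,4-dimethoxyphenyl)-8-methoxy-1,2,3,4-tetrahydronaphthalene-1,2-diol F1 (racemic).
  - TsOH in warm toluene would ionize the tertiary dibenzylic hydroxyl, and a 1,2-hydride shift would give the tetralone 7-(benzyloxy)-1-(3,4-dimethoxyphenyl)-8-methoxy-3,4-dihydronaphthalen-2(1H)-one F2.
  - Claisen formylation with ethyl formate and NaH in THF would go to C3, the only position whose product forms a stabilized enolate, and give (3Z)-7-(benzyloxy)-1-(3,4-dimethoxyphenyl)-3-(hydroxymethylidene)-8-methoxy-3,4-dihydronaphthalen-2(1H)-one F3.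
  - Dehydrogenation with DDQ would aromatize ring B to 20.
  - In this sequence C2 is the aldehyde carbon of 10 and the formyl carbon comes from ethyl formate.

**Step 7.**
- What may go wrong: slow or reversible addition to the ketone, whose carbonyl is flanked by two ortho substituents on ring A and deactivated by the electron-rich ring C, so that intermolecular self-condensation of the aldehyde takes over.
- Fallback (sets out from 8, returns at 12): a stronger, irreversibly formed nucleophile would be used.
  - Heck coupling of 8 with acrolein diethyl acetal (Pd(OAc)2, n-Bu4NCl, n-Bu3N, DMF, 90 °C; β-hydride elimination towards the acetal carbon and hydrolysis of the ketene acetal) would give ethyl 3-[4-(benzyloxy)-2-(3,4-dimethoxybenzoyl)-3-methoxyphenyl]propanoate F4.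
  - LiN(SiMe3)2 in THF at −78 to 0 °C would close the ester enolate onto the ketone to give ethyl 5-(benzyloxy)-3-(3,4-dimethoxyphenyl)-3-hydroxy-4-methoxy-2,3-dihydro-1H-indene-2-carboxylate F5.
  - TsOH in warm toluene would dehydrate it to ethyl 5-(benzyloxy)-3-(3,4-dimethoxyphenyl)-4-methoxy-1H-indene-2-carboxylate F6.
  - i-Bu2AlH (CH2Cl2, −78 °C) would reduce the ester to [5-(benzyloxy)-3-(3,4-dimethoxyphenyl)-4-methoxy-1H-inden-2-yl]methanol F7, and MnO2 (CH2Cl2, rt) would oxidize it to 12.

**Step 10.**
- What may go wrong: protonation of the hindered aryllithium (loss of the halogen without oxygenation), sluggish borylation at a carbon with two ortho substituents, deprotonation of the benzylic OCH2 with Wittig rearrangement, or over-oxidation of the electron-rich naphtholate by peroxide and air.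
- Fallback (sets out from 16, returns at 19, which the same acid treatment converts into 20): palladium-catalysed hydroxylation of the aryl bromide with Pd2(dba)3, 2-di-tert-butylphosphino-2',4',6'-triisopropylbiphenyl and KOH in 1,4-dioxane/water at 100 °C. This is a C–O coupling that avoids organolithium and peroxide and makes no new compound.

**Step 11.**
- What may go wrong: over-reduction of the formyl group to the hydroxymethyl or methyl group on the palladium surface before debenzylation is complete.
- Fallback (sets out from 20, returns at 21): Lewis-acid debenzylation with BCl3 and pentamethylbenzene as cation scavenger in CH2Cl2 at −78 °C. It involves no hydrogen and leaves the aldehyde and the methyl ethers alone at that temperature.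

## Further compounds

F1 | step 9 | 7-(benzyloxy)-1-(3,4-dimethoxyphenyl)-8-methoxy-1,2,3,4-tetrahydronaphthalene-1,2-diol (cis, racemic; one enantiomer drawn) | O[C@@H]1CCc2ccc(OCc3ccccc3)c(OC)c2[C@@]1(O)c1ccc(OC)c(OC)c1
F2 | step 9 | 7-(benzyloxy)-1-(3,4-dimethoxyphenyl)-8-methoxy-3,4-dihydronaphthalen-2(1H)-one (racemic) | O=C1CCc2ccc(OCc3ccccc3)c(OC)c2C1c1ccc(OC)c(OC)c1
F3 | step 9 | (3Z)-7-(benzyloxy)-1-(3,4-dimethoxyphenyl)-3-(hydroxymethylidene)-8-methoxy-3,4-dihydronaphthalen-2(1H)-one (racemic) | O/C=C1/Cc2ccc(OCc3ccccc3)c(OC)c2C(c2ccc(OC)c(OC)c2)C1=O
F4 | step 7 | ethyl 3-[4-(benzyloxy)-2-(3,4-dimethoxybenzoyl)-3-methoxyphenyl]propanoate | CCOC(=O)CCc1ccc(OCc2ccccc2)c(OC)c1C(=O)c1ccc(OC)c(OC)c1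
F5 | step 7 | ethyl 5-(benzyloxy)-3-(3,4-dimethoxyphenyl)-3-hydroxy-4-methoxy-2,3-dihydro-1H-indene-2-carboxylate (racemic, mixture of diastereomers) | CCOC(=O)C1Cc2ccc(OCc3ccccc3)c(OC)c2C1(O)c1ccc(OC)c(OC)c1
F6 | step 7 | ethyl 5-(benzyloxy)-3-(3,4-dimethoxyphenyl)-4-methoxy-1H-indene-2-carboxylate | CCOC(=O)C1=C(c2ccc(OC)c(OC)c2)c2c(OC)c(OCc3ccccc3)ccc2C1
F7 | step 7 | [5-(benzyloxy)-3-(3,4-dimethoxyphenyl)-4-methoxy-1H-inden-2-yl]methanol | OCC1=C(c2ccc(OC)c(OC)c2)c2c(OC)c(OCc3ccccc3)ccc2C1
F0 | step 10 | none | none
F0 | step 11 | none | none
A1 | alternative 1 | methyl 3-{4-(benzyloxy)-2-[1-(3,4-dimethoxyphenyl)-2-methoxy-2-oxoethyl]-3-methoxyphenyl}propanoate (racemic) | COC(=O)CCc1ccc(OCc2ccccc2)c(OC)c1C(C(=O)OC)c1ccc(OC)c(OC)c1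
A2 | alternative 1 | methyl 6-(benzyloxy)-4-(3,4-dimethoxyphenyl)-3-hydroxy-5-methoxy-1,4-dihydronaphthalene-2-carboxylate (enol form, racemic) | COC(=O)C1=C(O)C(c2ccc(OC)c(OC)c2)c2c(OC)c(OCc3ccccc3)ccc2C1
A3 | alternative 2 | 7-(benzyloxy)-1-(3,4-dimethoxyphenyl)-1-hydroxy-8-methoxy-3,4-dihydronaphthalen-2(1H)-one (racemic) | O=C1CCc2ccc(OCc3ccccc3)c(OC)c2C1(O)c1ccc(OC)c(OC)c1
A4 | alternative 3 | 1-[3-(benzyloxy)-6-ethenyl-2-methoxyphenyl]-3-{[(tert-butyldimethylsilyl)oxy]methyl}-1-(3,4-dimethoxyphenyl)but-3-en-2-one (racemic) | C=Cc1ccc(OCc2ccccc2)c(OC)c1C(c1ccc(OC)c(OC)c1)C(=O)C(=C)CO[Si](C)(C)C(C)(C)C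
A5 | alternative 3 | 7-(benzyloxy)-3-[(tert-butyldimethylsilyloxy)methyl]-1-(3,4-dimethoxyphenyl)-8-methoxynaphthalen-2-ol | CC(C)(C)[Si](C)(C)OCc1cc2ccc(OCc3ccccc3)c(OC)c2c(-c2ccc(OC)c(OC)c2)c1O
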